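**Assumption:** the SMILES is read as the (3S)-chroman, and that enantiomer is made; 2,3-dimethoxyphenol and 3,3-diethoxypropan-1-ol are taken as inexpensive catalogue chemicals.

**Retrosynthetic overview**
- Quinone ⇐ hydroquinone (air oxidation) ⇐ a cis-pterocarpan, by hydrogenolysis of its benzylic C–O bond and its one O-benzyl group; C3 is already in place.
- cis-Pterocarpan ⇐ a 3-aryloxypropanal + 2,3-dimethoxy-1,4-benzoquinone: amine-catalysed enantioselective α-arylation (C3–aryl bond, sets C3) with hemiacetal closure, then Friedel–Crafts closure of C4–C4a in the same flask.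
- 3-Aryloxypropanal ⇐ aryl bromide + 3,3-diethoxypropan-1-ol (Pd C–O coupling) ⇐ 2,6-dimethoxyphenol (O-benzylation, bromination); quinone ⇐ 2,3-dimethoxyphenol.
- Ring order: both carbocycles are bought as benzene rings; the dihydrofuran ring and then the pyran ring close in one operation; the dihydrofuran ring is opened again in the last step, when its arene becomes the quinone.

**Route**

Step 1
Reactants: 1 2,6-dimethoxyphenol
Product: 2 2-(benzyloxy)-1,3-dimethoxybenzene
Conditions: BnBr, K2CO3, DMF, 60 °C
Reagents that add atoms: benzyl bromide, BrCc1ccccc1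
Why: Williamson ether synthesis of the acidic phenol with a benzylic bromide installs the only protecting group of the route, which is removed in step 6.

Step 2
Reactants: 2 2-(benzyloxy)-1,3-dimethoxybenzene
Product: 3 2-(benzyloxy)-4-bromo-1,3-dimethoxybenzene
Conditions: NBS (1.0 equiv), MeCN, 0 °C to rt
Reagents that add atoms: N-bromosuccinimide, O=C1CCC(=O)N1Br
Why: Electrophilic aromatic bromination goes to C4 (ortho to one methoxy, para to the other) because the central benzyloxy group is twisted out of conjugation, as in the bromination of 1,2,3-trimethoxybenzene.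

Step 3
Reactants: 3 2-(benzyloxy)-4-bromo-1,3-dimethoxybenzene; 4 3,3-diethoxypropan-1-ol
Product: 6 3-[3-(benzyloxy)-2,4-dimethoxyphenoxy]propanal, via aryl ether acetal 5 (not isolated)
Conditions: [Pd(C3H5)Cl]2 (1.5 mol%), RockPhos [2-(di-tert-butylphosphino)-3-methoxy-6-methyl-2′,4′,6′-triisopropylbiphenyl] (4.5 mol%), Cs2CO3, toluene, 90 °C; filter, concentrate; then p-TsOH·H2O (5 mol%), acetone–H2O, rt
Reagents that add atoms: water, O
Why: Buchwald–Hartwig-type Pd-catalysed C–O cross-coupling of the electron-rich aryl bromide with a primary alcohol (the bulky biarylphosphine suppresses β-hydride elimination) is followed by acid-catalysed acetal hydrolysis, in which water delivers the aldehyde oxygen.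

Step 4
Reactants: 7 2,3-dimethoxyphenol
Product: 8 2,3-dimethoxycyclohexa-2,5-diene-1,4-dione (2,3-dimethoxy-1,4-benzoquinone)
Conditions: K2[ON(SO3)2] (2.2 equiv), KH2PO4, H2O–acetone, 0 °C to rt
Reagents that add atoms: potassium nitrosodisulfonate, [K+].[K+].[O]N(S(=O)(=O)[O-])S(=O)(=O)[O-]
Why: Teuber oxidation, in which two equivalents of the nitroxyl radical oxidise the phenol through its phenoxyl radical at the free para position to give the p-quinone.

Step 5
Reactants: 6 3-[3-(benzyloxy)-2,4-dimethoxyphenoxy]propanal; 8 2,3-dimethoxycyclohexa-2,5-diene-1,4-dione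
Product: 10 (6aS,11aS)-3-(benzyloxy)-2,4,9,10-tetramethoxy-6a,11a-dihydro-6H-[1]benzofuro[3,2-c]chromen-8-ol, via hemiacetal 9 (not isolated)
Conditions: (S)-2-[diphenyl(trimethylsilyloxy)methyl]pyrrolidine (20 mol%), 8 (1.1 equiv), EtOH–H2O, −25 °C; toluene azeotrope, then CH2Cl2 (0.02 M), 4 Å MS, BF3·OEt2 (50 mol%), −78 to −30 °C
Reagents that add atoms: none
Why: Proposed new method: the E-enamine of 6 adds through its face remote from the CPh2(OSiMe3) group to the unsubstituted C=C of quinone 8 (steric-shielding model, setting C3 as S; the (R)-catalyst would give the antipode), tautomerisation and hydrolysis give a hydroquinone aldehyde that closes with its ortho OH to hemiacetal 9 (dihydrofuran ring), and BF3 then ionises 9 to an aryloxy-stabilised oxocarbenium ion that is trapped by the arene carbon ortho to the ether oxygen and para to OBn in a six-membered Friedel–Crafts closure that can only be cis-fused (pyran ring, C11a fixed by C6a); the closest known reactions are the organocatalytic α-arylation of aldehydes with quinones and oxa-Pictet–Spengler-type Friedel–Crafts closures of lactol-derived oxocarbenium ions.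

Step 6
Reactants: 10 (6aS,11aS)-3-(benzyloxy)-2,4,9,10-tetramethoxy-6a,11a-dihydro-6H-[1]benzofuro[3,2-c]chromen-8-ol
Product: 12 5-[(3S)-7-hydroxy-6,8-dimethoxy-3,4-dihydro-2H-chromen-3-yl]-2,3-dimethoxycyclohexa-2,5-diene-1,4-dione, via hydroquinone 11 (not isolated)
Conditions: H2 (1 atm), 10% Pd/C, EtOAc–AcOH (10:1), rt; N2 purge; then air, rt
Reagents that add atoms: none
Why: Catalytic hydrogenolysis cleaves the doubly activated benzylic C11a–O bond (the classical pterocarpan to 2′-hydroxyisoflavan reduction) and the O-benzyl ether without touching C3, and the electron-rich hydroquinone 11 is then dehydrogenated by air over the same Pd/C while the single hindered phenol is inert.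

**Compound list**

1 | 2,6-dimethoxyphenol | COc1cccc(OC)c1O | starting material
2 | 2-(benzyloxy)-1,3-dimethoxybenzene | COc1cccc(OC)c1OCc1ccccc1 | intermediate
3 | 2-(benzyloxy)-4-bromo-1,3-dimethoxybenzene | COc1ccc(Br)c(OC)c1OCc1ccccc1 | intermediate
4 | 3,3-diethoxypropan-1-ol | CCOC(CCO)OCC | starting material
5 | 2-(benzyloxy)-4-(3,3-diethoxypropoxy)-1,3-dimethoxybenzene | CCOC(CCOc1ccc(OC)c(OCc2ccccc2)c1OC)OCC | intermediate
6 | 3-[3-(benzyloxy)-2,4-dimethoxyphenoxy]propanal | O=CCCOc1ccc(OC)c(OCc2ccccc2)c1OC | intermediate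
7 | 2,3-dimethoxyphenol | COc1cccc(O)c1OC | starting material
8 | 2,3-dimethoxycyclohexa-2,5-diene-1,4-dione | COC1=C(OC)C(=O)C=CC1=O | intermediate
9 | (3S)-3-{[3-(benzyloxy)-2,4-dimethoxyphenoxy]methyl}-6,7-dimethoxy-2,3-dihydro-1-benzofuran-2,5-diol (both anomers at C2) | COc1ccc(OC[C@H]2C(O)Oc3c2cc(O)c(OC)c3OC)c(OC)c1OCc1ccccc1 | intermediate
10 | (6aS,11aS)-3-(benzyloxy)-2,4,9,10-tetramethoxy-6a,11a-dihydro-6H-[1]benzofuro[3,2-c]chromen-8-ol (cis-pterocarpan) | COc1cc2c(c(OC)c1OCc1ccccc1)OC[C@H]1[C@@H]2Oc2c1cc(O)c(OC)c2OC | intermediate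
11 | 2-[(3S)-7-hydroxy-6,8-dimethoxy-3,4-dihydro-2H-chromen-3-yl]-5,6-dimethoxybenzene-1,4-diol | COc1cc2c(c(OC)c1O)OC[C@@H](C2)c1cc(O)c(OC)c(OC)c1O | intermediate
12 | 5-[(3S)-7-hydroxy-6,8-dimethoxy-3,4-dihydro-2H-chromen-3-yl]-2,3-dimethoxycyclohexa-2,5-diene-1,4-dione | COC1=C(OC)C(=O)C([C@H]2COc3c(cc(OC)c(O)c3OC)C2)=CC1=O | target

**Step count**

Total step count: 6. Longest linear sequence: 5 steps (steps 1, 2, 3, 5, 6).

**Steps most likely to fail, with fallbacks**

Step 5. Three things can go wrong. The β-aryloxy enamine may lose the phenoxide (retro-oxa-Michael). The dimethoxyquinone is a weaker acceptor than benzoquinone. In the acid stage, the oxocarbenium ion may lose the C3 proton to give a benzofuran instead of closing the pyran ring.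
The fallback sets out from 6 and comes back at 10. Aldehyde 6 is heated with p-TsOH in toluene at 80 °C. Intramolecular Friedel–Crafts hydroxyalkylation gives 7-(benzyloxy)-6,8-dimethoxy-3,4-dihydro-2H-chromen-4-ol F1, which loses water in the same flask to 7-(benzyloxy)-6,8-dimethoxy-2H-chromene F2. F2 and quinone 8 are then combined in CH2Cl2 at −78 °C with the chiral Lewis acid made from TiCl4, Ti(OiPr)4 and 2,2-dimethyl-α,α,α′,α′-tetraphenyl-1,3-dioxolane-4,5-dimethanol. The ligand enantiomer that gives the (6aS,11aS) series is fixed by one analytical run. The styrene-type C3 of F2 adds to the unsubstituted quinone carbon and the benzylic cation closes onto the neighbouring carbonyl oxygen (formal [3+2] cycloaddition), giving pterocarpan 10 with the pyran ring made first.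

Step 3. The hindered, electron-rich bromide may be reduced (β-hydride elimination from the Pd alkoxide) instead of coupled, and the acid stage may cyclise the product early.
The fallback sets out from 3 and comes back at 5. Bromine–lithium exchange (n-BuLi, THF, −78 °C, faster than benzylic deprotonation) gives [3-(benzyloxy)-2,4-dimethoxyphenyl]lithium F3. Trapping with B(OMe)3 gives dimethyl [3-(benzyloxy)-2,4-dimethoxyphenyl]boronate F4. Oxidation in the same flask with H2O2/NaOH gives 3-(benzyloxy)-2,4-dimethoxyphenol F5. Williamson alkylation of F5 with 3-bromo-1,1-diethoxypropane (K2CO3, DMF, 70 °C) gives acetal 5, which is hydrolysed as in step 3.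

Step 6. Hydrogenolysis of the ring C–O bond may be slow or incomplete next to the fast O-debenzylation.
The fallback sets out from 10 and comes back at 11. Ionic hydrogenation (Et3SiH, CF3CO2H, CH2Cl2, −20 °C) protonates the furan oxygen and opens the ring to the benzylic cation at C11a, which the silane reduces. This gives 2-[(3S)-7-(benzyloxy)-6,8-dimethoxy-3,4-dihydro-2H-chromen-3-yl]-5,6-dimethoxybenzene-1,4-diol F6. Plain O-debenzylation of F6 (H2, Pd/C, EtOAc) gives hydroquinone 11, which is oxidised by air as in step 6.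

**Further compounds**

F1 | step 5 | 7-(benzyloxy)-6,8-dimethoxy-3,4-dihydro-2H-chromen-4-ol (racemic) | COc1cc2C(O)CCOc2c(OC)c1OCc1ccccc1
F2 | step 5 | 7-(benzyloxy)-6,8-dimethoxy-2H-chromene | COc1cc2C=CCOc2c(OC)c1OCc1ccccc1
F3 | step 3 | [3-(benzyloxy)-2,4-dimethoxyphenyl]lithium | [Li]c1ccc(OC)c(OCc2ccccc2)c1OC
F4 | step 3 | dimethyl [3-(benzyloxy)-2,4-dimethoxyphenyl]boronate | COB(OC)c1ccc(OC)c(OCc2ccccc2)c1OC
F5 | step 3 | 3-(benzyloxy)-2,4-dimethoxyphenol | COc1ccc(O)c(OC)c1OCc1ccccc1
F6 | step 6 | 2-[(3S)-7-(benzyloxy)-6,8-dimethoxy-3,4-dihydro-2H-chromen-3-yl]-5,6-dimethoxybenzene-1,4-diol | COc1cc2c(c(OC)c1OCc1ccccc1)OC[C@@H](C2)c1cc(O)c(OC)c(OC)c1O
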